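The numbers in the tables stem from a simulated flask from invented constants.

A minute is the wrong unit for this flask, so I count time in clocks and go to powers of ten.

| setting | blue | teal | delta | theta |
|---|---|---|---|---|
| substrate | 31 mM | 56 mM | 25 mM | 48 mM |
| coupling partner | 45.6 mM | 45.6 mM | 45.6 mM | 45.6 mM |
| remark | run made earlier | run made earlier |  |  |
| time |  |  | 120 min | 40 min |

| run | time / min | target / % |
|---|---|---|
| blue | 2.50 | 6 |
| blue | 3.00 | 9 |
| blue | 5.00 | 14 |
| blue | 8.00 | 19 |
| blue | 12.0 | 27 |
| blue | 20.0 | 31 |
| blue | 30.0 | 44 |
| teal | 4.00 | 10 |
| teal | 8.00 | 16 |
| teal | 12.0 | 20 |
| teal | 15.0 | 26 |
| teal | 20.0 | 30 |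
| teal | 25.0 | 30 |
| teal | 30.0 | 34 |

(readings scatter by 2 percentage points)



* which one finishes higher in amount of target, in percent of the substrate charged ("neither" within 2 percentage points) (delta / theta / neither)
* amount of target at the end, in percent of the substrate charged, delta
* amount of target at the end, in percent of the substrate charged, theta

Both earlier runs start with a fractional rate of target formation that I read from 14% at 5.00 min in blue and 10% at 4.00 min in teal. The averaged reciprocal of that rate is 37.9 min: this is the coupling clock, a pseudo-first-order time with coupling partner held at its charge. These runs share one partner charge, so I assume, unproved, that the clock runs inversely with that charge; delta and theta hold the same charge and therefore the same clock.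

Now the ladder, as the log10 of time over clock. The last readings stand at −0.101, and target is still rising there in blue. One rung up, theta stops at 0.0239, later than the last readings, so I expect it a little above teal's last 34%. Delta stops at 0.501, later than any reading, so the readings give me no direct hold on it.

The forecast picks delta, with delta at 60% (47% to 77%) and theta at 40% (33% to 47%), saying "Delta has excess partner and long time".

The flask gives delta 48.6% and theta 38.6%, so delta finishes higher.

    coupling partner → decomposed reagent (k = 0.00330 /min)
    substrate + coupling partner ⇌ target + by-product (K = 0.970, k = 0.610 /M/min)
    target + by-product → side product (k = 0.240 /M/min)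

Delta's target stands at 51.8% after 60.0 min and is falling by the end, when it is made at 0.338 of the rate at which it is used, with side product at 15.3% after 120 min. The neighbour flask with 78 mM of coupling partner gets a clock of 22.1 min by the same scaling, which puts its end at 0.734, higher on the ladder than delta; it ends with target at 54.9% and side product at 23.0%.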